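**Numbering used throughout.** The lactone is O1–C2(=O)–C3–C4–C5. C7 is the benzylic carbon joining C3 to ring A (3,4-dimethoxyphenyl). C7' is the benzylic carbon joining C4 to ring B (3,4,5-trimethoxyphenyl).

## The problem

The target 15 is (3R,4R)-3-(3,4-dimethoxybenzyl)-4-(3,4,5-trimethoxybenzyl)dihydrofuran-2(3H)-one, a trans-dibenzylbutyrolactone with two different aryl rings. Its skeleton is the chain C7–C3–C4–C7' with one-carbon branches C2 (acyl) on C3 and C5 (CH2O) on C4, and the only ring is the lactone that joins these branches through O1. Of the two adjacent stereocentres, C3 is alpha to the carbonyl and can be equilibrated by base to the more stable trans arrangement, so C4 can control C3 but C3 cannot control C4. C4 is the real problem: it is a CH with three carbon arms, no heteroatom and no acidity, so its configuration has to be set during C–C bond formation. The lactone will not tolerate hydroxide, hydride or strong nucleophiles. The two electron-rich rings will not tolerate strong acids, Lewis acids that cleave aryl methyl ethers, or strong oxidants. A cation at C7' in particular would alkylate ring A para to its 3-methoxy group and close an aryltetralin. The feature that opens the route is that C4 carries the C5H2–O1 arm and also adjoins benzylic C7'. An oxygen placed temporarily on C7' stands 1,3 to O1, so C5 can be delivered from that oxygen through a silicon tether to C4 of a C3=C4 enoate. The C7' stereocentre then decides the face, and the benzylic C–O bond is finally removed by hydrogenolysis.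

## Retrosynthesis

**15 from 14 (C3–H).** C3 is not treated as a stereocentre to be made. The last operation is a base equilibration of lactone 14, which has C4 fixed and C3 as either epimer. This reduces the stereochemical problem to C4 alone, and asks of the forward reaction only that trans is the thermodynamic isomer, as it is for 3,4-dibenzyl lactones.

**14 from 13 (C7'–H to C7'–OH).** An oxygen is added retrosynthetically at C7' to give hydroxy lactone 13. No other position would do: only C7' is both next to C4 and benzylic, so that the oxygen can control C4 and can later be removed by hydrogenolysis. The forward step must cleave this C–O bond without strong acid, since ionisation at C7' leads to ring closure onto ring A.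

**13 from 11 through 12 (O1–C2, then C5–O and the O–H on C7').** Opening the lactone gives diol ester 12. Its 1,3-diol (O on C5 and O on C7') is the oxidation product of one five-membered ring, the 1,2-oxasilolane 11, in which C5 is bound to silicon and silicon to the C7' oxygen. The forward sequence needs a Tamao–Fleming oxidation, then lactonisation by the primary C5 hydroxyl and not by the benzylic one.

**11 from 10 (C4–C5, and C3–H).** This is the strategic cut. Cutting C4–C5 turns the oxasilolane into the acyclic (bromomethyl)dimethylsilyl ether 10 of an allylic alcohol, with a C3=C4 enoate as radical acceptor. Cuts at C3–C7 or C4–C7' would leave C4 to be made without a neighbouring control element. Here the tether forces delivery of C5 from the oxygen face, and the polarity is matched (nucleophilic alpha-silyl radical, electron-poor beta carbon). Precursor 10 has one stereocentre and no ring.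

**10 from 8 and 9 (Si–O).** The tether is installed by silylating carbinol 8 with chlorosilane 9, which also supplies carbon C5 of the target. The reaction only has to be mild enough for a gamma-hydroxy enoate.

**8 from 7 (C7'–H).** The carbinol comes from aryl ketone 7 by enantioselective carbonyl reduction. This is the single point where absolute configuration enters.

**7 from 6 and 4 (C3=C4).** A Wittig disconnection gives aryl glyoxal 6 and the alpha-benzylated stabilised ylide 4. The (E)-geometry it delivers places the ester trans to C7', so 8 cannot close to a butenolide. It also places the C7 benzyl group cis to C7', which supplies the allylic strain used for face control in the key step.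

**6 from 5; 4 from 1 and 2 through 3.** Glyoxal 6 is the methyl-oxidation product of acetophenone 5. Ylide 4 comes from C-alkylation of ylide 1 with benzyl bromide 2 via phosphonium salt 3. All four building blocks (1, 2, 5, 9) are commercial.

## Roads not taken

**Alternative 1:** Cut C7'–ring B and C3–C7 in one operation. A ring B aryl Grignard reagent with catalytic CuI (monovalent copper) would open the cyclopropane of the bicyclic malonate lactone A1 at its CH2. The resulting C3 enolate would then be benzylated in the same flask by bromide 2 to give lactone ester A2, and dealkoxycarbonylation and equilibration would finish the synthesis.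
- Merits: C4 comes from a one-step chiral-pool compound, both aryl groups are introduced in a single flask, and the whole route is about three steps.
- Weak points: the magnesium enolate of a malonate-type lactone, with copper salts present, is a sluggish partner for a benzylic bromide, so the tandem trapping may have to be split. The ester must then be removed at high temperature (Krapcho conditions) from a congested quaternary carbon.
- Comparison: on step count and on the source of chirality this road is clearly better than the chosen one. The chosen plan can set against it only that every C–C bond formation is a separately precedented operation, that its stereochemical intermediates are diastereomers and can be purified before the auxiliary centre is erased, and that 13 keeps an oxygen at C7' that gives access to 7'-oxygenated congeners.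

**Alternative 2:** Cut O1–C5 by a ring expansion. A Baeyer–Villiger monooxygenase of the cyclohexanone monooxygenase class (flavin, NADPH, O2) would insert oxygen next to one of the two enantiotopic CH2 groups of cyclobutanone A3 and give the (R)-lactone A4. Trans-selective alkylation of its enolate with bromide 2 would complete the target.
- Merits: about four steps, the C4 centre is created catalytically from an achiral ketone, and the final alkylation is the standard way to set trans.
- Weak points: both the level and the sense of enantioselection vary with enzyme and substrate, and a bulky trimethoxybenzyl group is not a typical substrate. An enzyme screen, cofactor recycling and dilute aqueous operation are needed.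
- Comparison: this road is shorter than the chosen plan. The chosen plan offers only small-molecule reagents and diastereomeric intermediates that can be purified.

**Alternative 3:** Cut O1–C2 and C2–C3 by carbonylation. Under CO with PdCl2 (divalent palladium), PPh3 and SnCl2 (divalent tin), homopropargylic alcohol A5 would close to the (E)-benzylidene lactone A6. Hydrogenation and epimerisation would follow.
- Merits: the lactone carbonyl comes from CO, and the ring and the C3 side chain are formed together.
- Weak points: the key step creates no stereocentre. The C4 centre must already be present in A5 as a propargylic carbon, and that needs a separate asymmetric synthesis of several steps. Hydrogenation then gives mainly the cis lactone, so the same final equilibration is required.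
- Comparison: this road is no shorter than the chosen plan and leaves the real problem, C4, unsolved by its key step. Its only advantage is that A6 is itself a lignan-type structure.

Key step: step 6

Assumption: in the oxazaborolidine reduction of 7, ring B is taken to act as the larger carbonyl flank, so the (S)-catalyst is written for the (R)-carbinol. If the sense proves reversed, the enantiomeric catalyst is used with nothing else changed.

## Route

Step 1
Reactants: 1 methyl (triphenylphosphoranylidene)acetate; 2 3,4-dimethoxybenzyl bromide
Product: 4 methyl 3-(3,4-dimethoxyphenyl)-2-(triphenylphosphoranylidene)propanoate, via phosphonium bromide 3 (not isolated)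
Conditions: EtOAc, reflux; then 2 M aq NaOH, CH2Cl2, 0 °C to rt
Reagents that add atoms: none
Why: C-alkylation of a stabilised phosphorus ylide by a benzylic bromide gives the phosphonium salt, and hydroxide then regenerates the alpha-substituted ylide; the salt is less acidic than that of 1, so transylidation does not drain it.

Step 2
Reactants: 5 3,4,5-trimethoxyacetophenone
Product: 6 2-oxo-2-(3,4,5-trimethoxyphenyl)acetaldehyde (handled as its hydrate)
Conditions: SeO2 (1.2 equiv), 1,4-dioxane–H2O (20:1), 100 °C
Reagents that add atoms: selenium dioxide, O=[Se]=O
Why: Riley oxidation of an aryl methyl ketone through its enol gives the aryl glyoxal; the methoxy-substituted ring is inert to SeO2 and there is no other enolisable position.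

Step 3
Reactants: 6 2-oxo-2-(3,4,5-trimethoxyphenyl)acetaldehyde; 4 methyl 3-(3,4-dimethoxyphenyl)-2-(triphenylphosphoranylidene)propanoate
Product: 7 methyl (E)-2-(3,4-dimethoxybenzyl)-4-oxo-4-(3,4,5-trimethoxyphenyl)but-2-enoate
Conditions: toluene, 60 °C, exclusion of light
Reagents that add atoms: none
Why: Wittig olefination; the stabilised ylide reacts only at the aldehyde carbon of the glyoxal, and alpha-substituted stabilised ylides give the alkene with ester and acyl group trans, which is the (E)-isomer needed later.

Step 4
Reactants: 7 methyl (E)-2-(3,4-dimethoxybenzyl)-4-oxo-4-(3,4,5-trimethoxyphenyl)but-2-enoate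
Product: 8 methyl (R,E)-2-(3,4-dimethoxybenzyl)-4-hydroxy-4-(3,4,5-trimethoxyphenyl)but-2-enoate
Conditions: (S)-1-methyl-3,3-diphenyltetrahydro-1H,3H-pyrrolo[1,2-c][1,3,2]oxazaborole [(S)-Me-CBS, 0.2 equiv], BH3·SMe2 (0.7 equiv), THF, −20 °C; MeOH quench
Reagents that add atoms: none
Why: Corey–Bakshi–Shibata reduction; the catalyst–borane complex binds the ketone oxygen and delivers hydride 1,2 to one face, and with ring B as the larger flank the (S)-catalyst should give the (R)-carbinol at C7', the only absolute stereochemical input of the route; ester and electron-poor alkene are not reduced at this temperature, and the configuration is to be confirmed by MTPA-ester analysis.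

Step 5
Reactants: 8 methyl (R,E)-2-(3,4-dimethoxybenzyl)-4-hydroxy-4-(3,4,5-trimethoxyphenyl)but-2-enoate; 9 (bromomethyl)chlorodimethylsilane
Product: 10 methyl (R,E)-4-{[(bromomethyl)dimethylsilyl]oxy}-2-(3,4-dimethoxybenzyl)-4-(3,4,5-trimethoxyphenyl)but-2-enoate
Conditions: imidazole (2.2 equiv), CH2Cl2, 0 °C; non-aqueous work-up, used promptly
Reagents that add atoms: none
Why: Silylation of a secondary alcohol with a chlorosilane; imidazole is basic enough to take up HCl but too weak to isomerise the gamma-hydroxy enoate to the gamma-keto ester, and C7' is not touched.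

Step 6
Reactants: 10 methyl (R,E)-4-{[(bromomethyl)dimethylsilyl]oxy}-2-(3,4-dimethoxybenzyl)-4-(3,4,5-trimethoxyphenyl)but-2-enoate
Product: 11 methyl 3-(3,4-dimethoxyphenyl)-2-[(4S,5R)-2,2-dimethyl-5-(3,4,5-trimethoxyphenyl)-1,2-oxasilolan-4-yl]propanoate (both epimers at C-2 of the propanoate)
Conditions: Bu3SnH (1.3 equiv, syringe pump over 6 h), 2,2'-azobis(2-methylpropionitrile) (AIBN, 0.1 equiv), benzene (0.01 M), 80 °C
Reagents that add atoms: none
Why: Bu3Sn• abstracts bromine from 10 to give the nucleophilic alpha-silyl radical at C5, which adds to C4, the beta carbon of the electron-poor enoate, and the resulting C3 radical alpha to the ester takes hydrogen from Bu3SnH and carries the chain. The closest known reaction type is the silicon-tethered radical cyclisation of (bromomethyl)dimethylsilyl ethers of allylic alcohols. The one ring formed, the 1,2-oxasilolane C5–Si–O–C7'–C4, closes in the 5-exo-trig mode; 6-endo attack at the fully substituted C3 is disfavoured by sterics and by polarity. C4 is controlled by C7': allylic 1,3-strain with the C7 benzyl group, which is cis to C7' on the alkene, holds the C7'–H bond in the alkene plane, so oxygen and ring B lie on opposite faces and the tether can deliver C5 only to the oxygen face; the C3 arm therefore ends trans to ring B on the new ring (4S,5R, C4 as in 15), and a chair-like transition state with ring B pseudo-equatorial predicts the same. C3 is formed in the hydrogen transfer and is not relied upon: an allylic-strain model predicts a bias toward the epimer that corresponds to 15, and step 9 corrects the rest. The step needs cyclisation to outrun direct reduction, which slow addition of the stannane should secure, and facial selectivity at C4, which the (E)-geometry of 10 should secure.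

Step 7
Reactants: 11 methyl 3-(3,4-dimethoxyphenyl)-2-[(4S,5R)-2,2-dimethyl-5-(3,4,5-trimethoxyphenyl)-1,2-oxasilolan-4-yl]propanoate
Product: 13 (4R)-3-(3,4-dimethoxybenzyl)-4-[(R)-hydroxy(3,4,5-trimethoxyphenyl)methyl]dihydrofuran-2(3H)-one (both C3 epimers), via diol ester 12 (not isolated)
Conditions: KF, KHCO3, 30% aq H2O2, THF–MeOH (1:1), rt to 40 °C; aq Na2S2O3 work-up; then 1,8-diazabicyclo[5.4.0]undec-7-ene (DBU, 0.1 equiv), toluene, rt
Reagents that add atoms: hydrogen peroxide, OO
Why: Tamao–Fleming oxidation: fluoride-activated silicon is attacked by peroxide and C5 migrates from silicon to oxygen, while the Si–O bond to C7' is simply hydrolysed, giving the 1,3-diol; base then closes the lactone through the unhindered primary C5 hydroxyl, the alternative lactone through the C7' oxygen being slower to form and strained by a cis relation of ring B and CH2OH.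

Step 8
Reactants: 13 (4R)-3-(3,4-dimethoxybenzyl)-4-[(R)-hydroxy(3,4,5-trimethoxyphenyl)methyl]dihydrofuran-2(3H)-one
Product: 14 (4R)-3-(3,4-dimethoxybenzyl)-4-(3,4,5-trimethoxybenzyl)dihydrofuran-2(3H)-one (both C3 epimers)
Conditions: H2 (4 atm), Pd(OH)2/C (20 wt%), EtOAc–EtOH (1:1), 40 °C
Reagents that add atoms: none
Why: Catalytic hydrogenolysis of a benzylic C–O bond activated by the electron-rich ring B; with no strong acid present, C7' should not ionise and Friedel–Crafts closure onto ring A is avoided, and C4 is not involved.

Step 9
Reactants: 14 (4R)-3-(3,4-dimethoxybenzyl)-4-(3,4,5-trimethoxybenzyl)dihydrofuran-2(3H)-one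
Product: 15 (3R,4R)-3-(3,4-dimethoxybenzyl)-4-(3,4,5-trimethoxybenzyl)dihydrofuran-2(3H)-one
Conditions: DBU (1.0 equiv), toluene, 100 °C
Reagents that add atoms: none
Why: Base-mediated epimerisation through the lactone enolate in an aprotic medium that cannot open the ring; C3 should equilibrate to the thermodynamically preferred trans relation to the fixed (4R) centre, which gives (3R,4R), and C4 carries no acidic hydrogen.

## Compound list

1 | methyl (triphenylphosphoranylidene)acetate | COC(=O)C=P(c1ccccc1)(c1ccccc1)c1ccccc1 | starting material
2 | 3,4-dimethoxybenzyl bromide | COc1ccc(CBr)cc1OC | starting material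
3 | [3-(3,4-dimethoxyphenyl)-1-methoxy-1-oxopropan-2-yl]triphenylphosphonium bromide | COC(=O)C(Cc1ccc(OC)c(OC)c1)[P+](c1ccccc1)(c1ccccc1)c1ccccc1.[Br-] | intermediate (not isolated)
4 | methyl 3-(3,4-dimethoxyphenyl)-2-(triphenylphosphoranylidene)propanoate | COC(=O)C(Cc1ccc(OC)c(OC)c1)=P(c1ccccc1)(c1ccccc1)c1ccccc1 | intermediate
5 | 3,4,5-trimethoxyacetophenone | COc1cc(C(C)=O)cc(OC)c1OC | starting material
6 | 2-oxo-2-(3,4,5-trimethoxyphenyl)acetaldehyde (handled as its hydrate) | COc1cc(C(=O)C=O)cc(OC)c1OC | intermediate
7 | methyl (E)-2-(3,4-dimethoxybenzyl)-4-oxo-4-(3,4,5-trimethoxyphenyl)but-2-enoate | COC(=O)/C(Cc1ccc(OC)c(OC)c1)=C/C(=O)c1cc(OC)c(OC)c(OC)c1 | intermediate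
8 | methyl (R,E)-2-(3,4-dimethoxybenzyl)-4-hydroxy-4-(3,4,5-trimethoxyphenyl)but-2-enoate | COC(=O)/C(Cc1ccc(OC)c(OC)c1)=C/[C@@H](O)c1cc(OC)c(OC)c(OC)c1 | intermediate
9 | (bromomethyl)chlorodimethylsilane | C[Si](C)(Cl)CBr | starting material
10 | methyl (R,E)-4-{[(bromomethyl)dimethylsilyl]oxy}-2-(3,4-dimethoxybenzyl)-4-(3,4,5-trimethoxyphenyl)but-2-enoate | COC(=O)/C(Cc1ccc(OC)c(OC)c1)=C/[C@@H](O[Si](C)(C)CBr)c1cc(OC)c(OC)c(OC)c1 | intermediate
11 | methyl 3-(3,4-dimethoxyphenyl)-2-[(4S,5R)-2,2-dimethyl-5-(3,4,5-trimethoxyphenyl)-1,2-oxasilolan-4-yl]propanoate, both epimers at C-2 of the propanoate (ring B trans to the side chain on the oxasilolane) | COC(=O)C(Cc1ccc(OC)c(OC)c1)[C@@H]1C[Si](C)(C)O[C@H]1c1cc(OC)c(OC)c(OC)c1 | intermediate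
12 | methyl (3R,4R)-2-(3,4-dimethoxybenzyl)-4-hydroxy-3-(hydroxymethyl)-4-(3,4,5-trimethoxyphenyl)butanoate, both C2 epimers | COC(=O)C(Cc1ccc(OC)c(OC)c1)[C@H](CO)[C@@H](O)c1cc(OC)c(OC)c(OC)c1 | intermediate (not isolated)
13 | (4R)-3-(3,4-dimethoxybenzyl)-4-[(R)-hydroxy(3,4,5-trimethoxyphenyl)methyl]dihydrofuran-2(3H)-one, both C3 epimers | COc1ccc(CC2C(=O)OC[C@@H]2[C@@H](O)c2cc(OC)c(OC)c(OC)c2)cc1OC | intermediate
14 | (4R)-3-(3,4-dimethoxybenzyl)-4-(3,4,5-trimethoxybenzyl)dihydrofuran-2(3H)-one, both C3 epimers | COc1ccc(CC2C(=O)OC[C@@H]2Cc2cc(OC)c(OC)c(OC)c2)cc1OC | intermediate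
15 | (3R,4R)-3-(3,4-dimethoxybenzyl)-4-(3,4,5-trimethoxybenzyl)dihydrofuran-2(3H)-one | COc1ccc(C[C@H]2C(=O)OC[C@@H]2Cc2cc(OC)c(OC)c(OC)c2)cc1OC | target

## Step count and risks

Total: 9 steps. Longest linear sequence: 8 steps (5 to 15, steps 2 to 9).

**Step 6 (key step).** The alpha-silyl radical may take hydrogen from the stannane before it cyclises. Facial discrimination at C4 may also be weaker than the allylic-strain argument suggests, which would cost material at the diastereomer separation of 11 or 13 and, if it passed unnoticed, enantiomeric purity of 15. Hydrolytic loss of the tether during handling of 10 is a third route to failure.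

The fallback replaces the tether by a ring as control element. It sets out from 7 and comes back at 14.
- Reduction of 7 with the enantiomeric oxazaborolidine gives methyl (S,E)-2-(3,4-dimethoxybenzyl)-4-hydroxy-4-(3,4,5-trimethoxyphenyl)but-2-enoate F1.
- Sensitised irradiation (benzophenone, 350 nm, MeCN) isomerises the alkene, and the (Z)-isomer lactonises in the flask to (S)-3-(3,4-dimethoxybenzyl)-5-(3,4,5-trimethoxyphenyl)furan-2(5H)-one F2.
- Benzophenone-sensitised photoaddition of methanol places the hydroxymethyl radical on C4 trans to ring B under neutral conditions. This gives (4R,5S)-3-(3,4-dimethoxybenzyl)-4-(hydroxymethyl)-5-(3,4,5-trimethoxyphenyl)dihydrofuran-2(3H)-one F3.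
- Hydrogenolysis of the benzylic lactone C–O bond (H2, Pd/C, EtOAc) gives (3R)-2-(3,4-dimethoxybenzyl)-3-(hydroxymethyl)-4-(3,4,5-trimethoxyphenyl)butanoic acid F4.
- F4 closes to 14 with catalytic p-toluenesulfonic acid in toluene. Acid is harmless at this stage because no oxygen is left on C7'.

**Step 4.** Both carbonyl substituents of 7 are unsaturated, so facial discrimination by the oxazaborolidine may be low or opposite to the sense assumed. Conjugate reduction of the twisted enone is a second failure mode.

The fallback creates C7' by face-selective addition to an aldehyde, where no size comparison of two pi-systems is involved. It sets out from bromide 2 and comes back at 8.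
- Commercial 3,4,5-trimethoxybenzaldehyde and methyl propiolate are joined by catalytic enantioselective alkynylation (Me2Zn with a chiral bis(prolinol)phenol ligand) to give methyl (S)-4-hydroxy-4-(3,4,5-trimethoxyphenyl)but-2-ynoate F5.
- Hydroxyl-directed trans-hydroalumination with NaAlH2(OCH2CH2OMe)2 at −70 °C and iodination of the vinylaluminium intermediate give methyl (R,Z)-4-hydroxy-2-iodo-4-(3,4,5-trimethoxyphenyl)but-2-enoate F6.
- Negishi coupling of F6 with the benzylzinc bromide made from 2 and zinc dust (Pd(PPh3)4, zerovalent palladium, THF) gives 8 with the benzyl group cis to C7'.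

**Step 7.** Under base, the acyl group may migrate to the benzylic oxygen, or the lactone may close through the wrong hydroxyl. A primary hydroxyl left free in this way would not converge cleanly in step 8. Incomplete lactonisation is the milder version of the same problem.

The fallback removes the benzylic oxygen before any lactone is made. It sets out from 12 (isolated by omitting the DBU treatment) and comes back at 15.
- Hydrogenolysis of 12 (H2, Pd(OH)2/C, EtOAc–EtOH) gives methyl (3R)-2-(3,4-dimethoxybenzyl)-3-(hydroxymethyl)-4-(3,4,5-trimethoxyphenyl)butanoate F7, in which only one hydroxyl remains.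
- DBU in toluene at 100 °C then lactonises F7 and equilibrates C3 in one operation to give 15.

**Step 8.** Without acid, C–O cleavage at C7' may be slow. Any acid added to speed it up invites ionisation at C7' and Friedel–Crafts closure onto ring A.

The fallback is a radical deoxygenation. It sets out from 13 and comes back at 14.
- Phenyl chlorothionoformate with pyridine and 4-(dimethylamino)pyridine in CH2Cl2 at 0 °C gives the O-phenyl thionocarbonate of 13 F8.
- Barton–McCombie reduction of F8 (Bu3SnH, AIBN, toluene, 80 °C) cleaves the benzylic C–O bond through the benzylic radical and gives 14.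

## Further compounds

F1 | step 6 | methyl (S,E)-2-(3,4-dimethoxybenzyl)-4-hydroxy-4-(3,4,5-trimethoxyphenyl)but-2-enoate | COC(=O)/C(Cc1ccc(OC)c(OC)c1)=C/[C@H](O)c1cc(OC)c(OC)c(OC)c1
F2 | step 6 | (S)-3-(3,4-dimethoxybenzyl)-5-(3,4,5-trimethoxyphenyl)furan-2(5H)-one | COc1ccc(CC2=C[C@@H](c3cc(OC)c(OC)c(OC)c3)OC2=O)cc1OC
F3 | step 6 | (4R,5S)-3-(3,4-dimethoxybenzyl)-4-(hydroxymethyl)-5-(3,4,5-trimethoxyphenyl)dihydrofuran-2(3H)-one, both C3 epimers | COc1ccc(CC2C(=O)O[C@H](c3cc(OC)c(OC)c(OC)c3)[C@H]2CO)cc1OC
F4 | step 6 | (3R)-2-(3,4-dimethoxybenzyl)-3-(hydroxymethyl)-4-(3,4,5-trimethoxyphenyl)butanoic acid, both C2 epimers | OC(=O)C(Cc1ccc(OC)c(OC)c1)[C@H](CO)Cc1cc(OC)c(OC)c(OC)c1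
F5 | step 4 | methyl (S)-4-hydroxy-4-(3,4,5-trimethoxyphenyl)but-2-ynoate | COC(=O)C#C[C@@H](O)c1cc(OC)c(OC)c(OC)c1
F6 | step 4 | methyl (R,Z)-4-hydroxy-2-iodo-4-(3,4,5-trimethoxyphenyl)but-2-enoate | COC(=O)/C(I)=C/[C@@H](O)c1cc(OC)c(OC)c(OC)c1
F7 | step 7 | methyl (3R)-2-(3,4-dimethoxybenzyl)-3-(hydroxymethyl)-4-(3,4,5-trimethoxyphenyl)butanoate, both C2 epimers | COC(=O)C(Cc1ccc(OC)c(OC)c1)[C@H](CO)Cc1cc(OC)c(OC)c(OC)c1
F8 | step 8 | O-{(R)-[(3R)-4-(3,4-dimethoxybenzyl)-5-oxotetrahydrofuran-3-yl](3,4,5-trimethoxyphenyl)methyl} O-phenyl carbonothioate, both epimers at the benzyl-bearing ring carbon | COc1ccc(CC2C(=O)OC[C@@H]2[C@@H](OC(=S)Oc2ccccc2)c2cc(OC)c(OC)c(OC)c2)cc1OC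
A1 | alternative 1 | methyl (1S,5R)-2-oxo-3-oxabicyclo[3.1.0]hexane-1-carboxylate | COC(=O)[C@]12C[C@H]1COC2=O
A2 | alternative 1 | methyl (3R,4R)-3-(3,4-dimethoxybenzyl)-2-oxo-4-(3,4,5-trimethoxybenzyl)tetrahydrofuran-3-carboxylate | COc1ccc(C[C@@]2(C(=O)OC)C(=O)OC[C@@H]2Cc2cc(OC)c(OC)c(OC)c2)cc1OC
A3 | alternative 2 | 3-(3,4,5-trimethoxybenzyl)cyclobutan-1-one | COc1cc(CC2CC(=O)C2)cc(OC)c1OC
A4 | alternative 2 | (R)-4-(3,4,5-trimethoxybenzyl)dihydrofuran-2(3H)-one | O=C1OC[C@H](Cc2cc(OC)c(OC)c(OC)c2)C1
A5 | alternative 3 | (R)-4-(3,4-dimethoxyphenyl)-2-(3,4,5-trimethoxybenzyl)but-3-yn-1-ol | OC[C@H](Cc1cc(OC)c(OC)c(OC)c1)C#Cc1ccc(OC)c(OC)c1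
A6 | alternative 3 | (R,E)-3-(3,4-dimethoxybenzylidene)-4-(3,4,5-trimethoxybenzyl)dihydrofuran-2(3H)-one | COc1ccc(/C=C2/C(=O)OC[C@@H]2Cc2cc(OC)c(OC)c(OC)c2)cc1OC
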